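**Assumptions:** The target (3,5,6,7,8,4'-hexamethoxyflavone, C21H22O8) has no stereocentres, so it is achiral and no enantiocontrol is needed. Pentamethoxybenzene (CAS 13909-75-6) is taken as a catalogue starting material; I could not confirm supplier availability here.

**Retrosynthetic overview**
1. The C2–aryl bond is cut last: the B-ring is attached by C2–H zincation and Negishi arylation of a fully substituted 3-methoxychromone, avoiding the usual chalcone/Algar–Flynn–Oyamada or Baker–Venkataraman logic.
2. The pyranone (C) ring comes from a one-carbon enaminone annulation (DMF-DMA) of a 2-hydroxyaryl methoxymethyl ketone.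
3. The phenol comes from chelation-controlled mono-demethylation of a symmetric pentamethoxyphenyl ketone, where both ortho OMe groups are equivalent, so there is no regiochemical issue.
4. The ketone comes from ortho-lithiation of pentamethoxybenzene and acylation with a methoxyacetyl Weinreb amide.
5. Ring order: A-ring purchased, C-ring formed in step 3, B-ring appended in step 4.

**Step 1**
Reactants: 1, pentamethoxybenzene; 2, N,2-dimethoxy-N-methylacetamide (methoxyacetic acid Weinreb amide)
Product: 3, 2-methoxy-1-(2,3,4,5,6-pentamethoxyphenyl)ethan-1-one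
Conditions: n-BuLi (1.1 equiv), TMEDA, THF, 0 °C → rt, 1 h; then 2 (1.2 equiv), −78 → 0 °C; sat. NH4Cl
Reagents that add atoms: N,2-dimethoxy-N-methylacetamide, COCC(=O)N(C)OC
Why: Directed ortho-lithiation removes the only aryl H, which is flanked by two OMe groups, and the aryllithium undergoes Weinreb ketone synthesis, where the stable chelated tetrahedral intermediate prevents over-addition.

**Step 2**
Reactants: 3, 2-methoxy-1-(2,3,4,5,6-pentamethoxyphenyl)ethan-1-one
Product: 4, 1-(2-hydroxy-3,4,5,6-tetramethoxyphenyl)-2-methoxyethan-1-one
Conditions: BCl3 (1.1 equiv, 1 M in CH2Cl2), CH2Cl2, −78 → 0 °C; aq. NaHCO3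
Reagents that add atoms: none
Why: Chelation-controlled Lewis-acid demethylation: BCl3 bound to the ketone cleaves only an ortho OMe through a six-membered boron chelate, the resulting aryloxyboron chelate blocks a second cleavage, and the two ortho OMe groups are equivalent; the aliphatic OMe and the non-chelated aryl OMe groups survive at ≤0 °C with one equivalent.

**Step 3**
Reactants: 4, 1-(2-hydroxy-3,4,5,6-tetramethoxyphenyl)-2-methoxyethan-1-one; 5, N,N-dimethylformamide dimethyl acetal (DMF-DMA)
Product: 6, 3,5,6,7,8-pentamethoxy-4H-chromen-4-one
Conditions: DMF-DMA (3 equiv), toluene, 105 °C; concentrate; then 2 M HCl, CH2Cl2, rt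
Reagents that add atoms: DMF-DMA, COC(OC)N(C)C (supplies the C2 methine carbon)
Why: Enaminone annulation: the α-methoxy methylene condenses with DMF-DMA to give ArCO–C(OMe)=CH–NMe2, and the ortho phenol closes by intramolecular oxa-Michael addition and loss of Me2NH, as in the standard deoxybenzoin-to-isoflavone synthesis.

**Step 4 (key step)**
Reactants: 6, 3,5,6,7,8-pentamethoxy-4H-chromen-4-one; 7, 4-iodoanisole
Product: 8, 3,5,6,7,8-pentamethoxy-2-(4-methoxyphenyl)-4H-chromen-4-one (3-methoxytangeretin)
Conditions: TMPZnCl·LiCl (1.3 equiv), THF, 25 °C, 2 h; then 7 (1.2 equiv), Pd(dba)2 (3 mol%), P(2-furyl)3 (6 mol%), 50 °C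
Reagents that add atoms: 4-iodoanisole, COc1ccc(I)cc1
Why: Directed C–H zincation followed by Negishi cross-coupling: C2–H is the only sp2 C–H in 6 and is acidified by the ring oxygen and the adjacent 3-OMe, the mild zinc amide tolerates the pyranone carbonyl, and the C2-zinc species cannot ring-open by β-elimination; the 3-methoxychromone substrate is an extension of the known chromone C2-zincation.

**Compound list**
1 | pentamethoxybenzene | COc1cc(OC)c(OC)c(OC)c1OC | starting material
2 | N,2-dimethoxy-N-methylacetamide | COCC(=O)N(C)OC | starting material
3 | 2-methoxy-1-(2,3,4,5,6-pentamethoxyphenyl)ethan-1-one | COCC(=O)c1c(OC)c(OC)c(OC)c(OC)c1OC | intermediate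
4 | 1-(2-hydroxy-3,4,5,6-tetramethoxyphenyl)-2-methoxyethan-1-one | COCC(=O)c1c(O)c(OC)c(OC)c(OC)c1OC | intermediate
5 | N,N-dimethylformamide dimethyl acetal | COC(OC)N(C)C | starting material (reagent)
6 | 3,5,6,7,8-pentamethoxy-4H-chromen-4-one | COc1coc2c(OC)c(OC)c(OC)c(OC)c2c1=O | intermediate
7 | 4-iodoanisole | COc1ccc(I)cc1 | starting material
8 | 3-methoxytangeretin, 3,5,6,7,8-pentamethoxy-2-(4-methoxyphenyl)-4H-chromen-4-one (achiral) | COc1ccc(-c2oc3c(OC)c(OC)c(OC)c(OC)c3c(=O)c2OC)cc1 | target

**Total step count:** 4
**Longest linear sequence:** 4 steps (1 → 3 → 4 → 6 → 8)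

**Three steps most likely to fail, with fallbacks**
1. Step 4 (C2 zincation/Negishi): metalation of the electron-rich, hindered chromone may be sluggish, or the coupling may stall. Fallback: abandon C–H arylation and build the C-ring with the B-ring already in place. O-acylate phenol 4 with 4-methoxybenzoyl chloride, perform Baker–Venkataraman rearrangement (KOH, pyridine) to the 2-methoxy-1,3-diketone, and cyclodehydrate (H2SO4/AcOH) to 8.
2. Step 3 (DMF-DMA annulation): the chelated, hindered α-methoxy ketone may condense slowly, or DMF-DMA may O-methylate the phenol back to 3. Fallback: reverse the order. Condense the non-phenolic ketone 3 with DMF-DMA to its enaminone, then close the ring by demethylative cyclization (BBr3 or TMSI), in which the ortho OMe oxygen attacks the activated enaminone and loses its methyl group.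
3. Step 1 (ArLi plus Weinreb amide): the hindered 2,6-dimethoxyaryllithium may enolize the amide or attack its N–OMe group by E2 instead of adding. Fallback: add the aryllithium to methoxyacetaldehyde to give the carbinol, then oxidize with Dess–Martin periodinane to ketone 3.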